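**Retrosynthetic overview**
- The target is reached last by global desilylation, after Yamaguchi esterification of the C8 hydroxyl with the silyl-protected acid from the (S)-Roche ester.
- The ten-membered carbocycle is closed first, at C6–C7, by a chromium-catalysed ring-closing 2-(methoxycarbonyl)allylation of a bromo-enoate/enal; the trans γ-lactone closes in the same flask.
- The bromo-enoate comes from a C6/C7 dialdehyde (double Swern of a linear silyl ether) by Baylis–Hillman reaction at C7 and SN2′ bromination.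
- The linear chain is made by a palladium-catalysed Negishi C3–C4 coupling of fragment A (C7–C10, C14, C1–C3) with fragment B (C4–C6, C15).
- Fragment A comes from 2,3-dihydrofuran, MeLi and (R)-glycidol; fragment B from but-2-yne-1,4-diol.

Assumption: atoms carry germacranolide labels (C1=C10, C4=C5, C6 lactone oxygen, C7, C8 ester oxygen, C11=C13 methylene, C12 carbonyl, C14 methyl, C15 hydroxymethyl). The target is taken as drawn: 6R,7R,8S,2′S, C1=C10 Z (C2 cis to C9), C15 cis to C6 across C4=C5.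

**Fragment A**

Step 1
Reactants: 1 2,3-dihydrofuran
Product: 4 (3Z)-4-iodopent-3-en-1-ol, via 5-lithio-2,3-dihydrofuran 2 (not isolated), via alkenyl methylcuprate 3 (not isolated)
Conditions: t-BuLi, THF, −78 to 0 °C; Me2CuLi (from MeLi and CuI), Et2O/Me2S, −78 °C to rt; I2, THF, −78 °C; aq NH4Cl/Na2S2O3
Reagents that add atoms: methyllithium, [Li]C; iodine, II
Why: α-Lithiation of the enol ether and a Kocienski 1,2-metalate rearrangement (methyl migrates from copper to carbon with inversion, expelling the ring oxygen) put copper cis to the oxyethyl chain, and iodinolysis with retention fixes the Z geometry of the future C1=C10 bond.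

Step 2
Reactants: 5 (R)-glycidol
Product: 6 (2S)-triethyl(oxiran-2-ylmethoxy)silane
Conditions: TESCl, imidazole, CH2Cl2, 0 °C
Reagents that add atoms: chlorotriethylsilane, CC[Si](Cl)(CC)CC
Why: Silyl ether formation under non-alkoxide conditions avoids Payne rearrangement, so the epoxide stereocentre (future C8) is kept.

Step 3
Reactants: 4 (3Z)-4-iodopent-3-en-1-ol; 6 (2S)-triethyl(oxiran-2-ylmethoxy)silane
Product: 8 (2S,4Z)-4-methyl-1-[(triethylsilyl)oxy]hept-4-ene-2,7-diol, via dilithio alkoxide 7 (not isolated)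
Conditions: MeLi (1.05 equiv) then t-BuLi (2.1 equiv), Et2O, −78 °C; 6 (0.8 equiv), BF3·OEt2 (2.2 equiv), −78 °C; aq NaHCO3
Reagents that add atoms: none
Why: Iodine–lithium exchange with retention of alkene geometry and BF3-promoted SN2 opening of the epoxide at its CH2 terminus form C9–C10, leaving C8 untouched (S).

Step 4
Reactants: 8 (2S,4Z)-4-methyl-1-[(triethylsilyl)oxy]hept-4-ene-2,7-diol
Product: 9 (2S,4Z)-7-iodo-4-methyl-1-[(triethylsilyl)oxy]hept-4-en-2-ol
Conditions: I2, PPh3, imidazole, CH2Cl2, 0 °C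
Reagents that add atoms: iodine, II
Why: Appel iodination is much faster at the primary (C3) alcohol than at the hindered secondary C8 alcohol.

Step 5
Reactants: 9 (2S,4Z)-7-iodo-4-methyl-1-[(triethylsilyl)oxy]hept-4-en-2-ol
Product: 10 (2S,4Z)-7-iodo-4-methyl-1,2-bis[(triethylsilyl)oxy]hept-4-ene
Conditions: TESCl, imidazole, DMAP (cat.), CH2Cl2, 0 °C to rt
Reagents that add atoms: chlorotriethylsilane, CC[Si](Cl)(CC)CC
Why: Routine silylation of the remaining secondary alcohol protects C8–OH through the ring closure.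

**Fragment B**

Step 6
Reactants: 11 but-2-yne-1,4-diol
Product: 12 (2E)-2-(tributylstannyl)but-2-ene-1,4-diol
Conditions: Bu3SnH, Pd(PPh3)2Cl2 (2 mol%), THF, 0 °C to rt
Reagents that add atoms: tributyltin hydride, CCCC[SnH](CCCC)CCCC
Why: Palladium-catalysed syn hydrostannation of the symmetric alkyne places tin and hydrogen cis, giving the E stannane (tin trans to the future C6).

Step 7
Reactants: 12 (2E)-2-(tributylstannyl)but-2-ene-1,4-diol
Product: 13 (2E)-2-(tributylstannyl)-4-[(triethylsilyl)oxy]but-2-en-1-ol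
Conditions: TESCl (1.0 equiv), imidazole, CH2Cl2, −78 to −40 °C
Reagents that add atoms: chlorotriethylsilane, CC[Si](Cl)(CC)CC
Why: Regioselective silylation, because the hydroxyl remote from the bulky Bu3Sn group (future C6–OH) reacts first.

Step 8
Reactants: 13 (2E)-2-(tributylstannyl)-4-[(triethylsilyl)oxy]but-2-en-1-ol
Product: 14 (2E)-1-[(tert-butyldiphenylsilyl)oxy]-2-(tributylstannyl)-4-[(triethylsilyl)oxy]but-2-ene
Conditions: TBDPSCl, imidazole, DMAP (cat.), DMF, rt
Reagents that add atoms: tert-butyl(chloro)diphenylsilane, CC(C)(C)[Si](Cl)(c1ccccc1)c1ccccc1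
Why: Silylation of the hindered primary alcohol (future C15–OH) with a group that survives every later step until the end.

Step 9
Reactants: 14 (2E)-1-[(tert-butyldiphenylsilyl)oxy]-2-(tributylstannyl)-4-[(triethylsilyl)oxy]but-2-ene
Product: 15 (2E)-1-[(tert-butyldiphenylsilyl)oxy]-2-iodo-4-[(triethylsilyl)oxy]but-2-ene
Conditions: I2, CH2Cl2, NaHCO3, 0 °C; aq Na2S2O3, KF work-up
Reagents that add atoms: iodine, II
Why: Iododestannylation proceeds with retention of alkene geometry.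

**Union and ring closure**

Step 10
Reactants: 10 (2S,4Z)-7-iodo-4-methyl-1,2-bis[(triethylsilyl)oxy]hept-4-ene; 15 (2E)-1-[(tert-butyldiphenylsilyl)oxy]-2-iodo-4-[(triethylsilyl)oxy]but-2-ene
Product: 17 (2Z,6Z,9S)-3-{[(tert-butyldiphenylsilyl)oxy]methyl}-7-methyl-1,9,10-tris[(triethylsilyl)oxy]deca-2,6-diene, via alkylzinc iodide 16 (not isolated)
Conditions: Zn dust (activated), LiCl, THF, 40 °C; then 15, Pd(dppf)Cl2 (5 mol%), THF/NMP, 50 °C
Reagents that add atoms: none
Why: Zinc insertion into the primary iodide and Negishi sp3–sp2 cross-coupling with retention at the alkenyl iodide form C3–C4 and fix the C4=C5 geometry (C15 cis to C6).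

Step 11
Reactants: 17 (2Z,6Z,9S)-3-{[(tert-butyldiphenylsilyl)oxy]methyl}-7-methyl-1,9,10-tris[(triethylsilyl)oxy]deca-2,6-diene
Product: 18 (2Z,6Z,9S)-3-{[(tert-butyldiphenylsilyl)oxy]methyl}-7-methyl-9-[(triethylsilyl)oxy]deca-2,6-dienedial
Conditions: (COCl)2 (6 equiv), DMSO (12 equiv), CH2Cl2, −78 to −40 °C; Et3N, −78 to 0 °C; used crude
Reagents that add atoms: none
Why: Under Swern conditions primary triethylsilyl ethers are cleaved and oxidised directly to aldehydes, while the secondary triethylsilyl and the tert-butyldiphenylsilyl ethers survive.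

Step 12
Reactants: 18 (2Z,6Z,9S)-3-{[(tert-butyldiphenylsilyl)oxy]methyl}-7-methyl-9-[(triethylsilyl)oxy]deca-2,6-dienedial; 19 methyl acrylate
Product: 20 methyl (4S,6Z,10Z)-10-{[(tert-butyldiphenylsilyl)oxy]methyl}-3-hydroxy-6-methyl-2-methylidene-12-oxo-4-[(triethylsilyl)oxy]dodeca-6,10-dienoate (both C3 epimers)
Conditions: DABCO (1 equiv), methyl acrylate (5 equiv), 1,4-dioxane/H2O (1:1), rt, 24 h
Reagents that add atoms: none
Why: Morita–Baylis–Hillman reaction occurs at the α-silyloxy aldehyde (C7), which is far more electrophilic than the β,β-disubstituted enal (C6); the new carbinol centre is erased in step 13.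

Step 13
Reactants: 20 methyl (4S,6Z,10Z)-10-{[(tert-butyldiphenylsilyl)oxy]methyl}-3-hydroxy-6-methyl-2-methylidene-12-oxo-4-[(triethylsilyl)oxy]dodeca-6,10-dienoate
Product: 21 methyl (2Z,4S,6Z,10Z)-2-(bromomethyl)-10-{[(tert-butyldiphenylsilyl)oxy]methyl}-6-methyl-12-oxo-4-[(triethylsilyl)oxy]dodeca-2,6,10-trienoate
Conditions: NBS/Me2S (pre-mixed), CH2Cl2, −20 to 0 °C
Reagents that add atoms: N-bromosuccinimide, O=C1CCC(=O)N1Br
Why: Corey–Kim-type activation of the allylic alcohol and SN2′ attack of bromide give the favoured Z 2-(bromomethyl)enoate (either alkene isomer would feed the same allylchromium).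

Step 14
Reactants: 21 methyl (2Z,4S,6Z,10Z)-2-(bromomethyl)-10-{[(tert-butyldiphenylsilyl)oxy]methyl}-6-methyl-12-oxo-4-[(triethylsilyl)oxy]dodeca-2,6,10-trienoate
Product: 23 (3aS,4S,6Z,10Z,11aR)-10-{[(tert-butyldiphenylsilyl)oxy]methyl}-6-methyl-3-methylidene-4-[(triethylsilyl)oxy]-3a,4,5,8,9,11a-hexahydrocyclodeca[b]furan-2(3H)-one, via seco hydroxy ester 22 (not isolated)
Conditions: CrCl2 (15 mol%), (S,S)-3,6-di-tert-butyl-1,8-bis(4-isopropyl-4,5-dihydrooxazol-2-yl)carbazole (16 mol%), i-Pr2NEt (0.3 equiv), Mn powder (3 equiv), Cp2ZrCl2 (1.5 equiv), THF, rt, syringe-pump addition of 21 over 12 h (2 mM final); then PPTS (cat.), CH2Cl2, rt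
Reagents that add atoms: none
Why: Proposed new method: a chromium-catalysed, ligand-controlled ring-closing 2-(methoxycarbonyl)allylation that builds the ten-membered carbocycle from a γ-substituted, δ-silyloxy 2-(bromomethyl)enoate. Two divalent chromium centres (regenerated from trivalent chromium by Mn) reduce the allylic bromide to a ligand-bound allylchromium, which adds through its γ-carbon C7 to the C6 enal in a closed chair transition state. The C8 silyloxy centre fixes the C7 face (C8–H eclipses the alkene to avoid A1,3 strain, the tether lies on the attacking face, OTES is anti, so C11 ends trans to O8). The chiral ligand selects the si face of the aldehyde, so C6/C7 are anti (6R,7S). The Z C1=C10 alkene pre-folds the chain, Cp2ZrCl2 releases the chromium alkoxide, and hydroxy ester 22 closes to the trans γ-lactone. The closest known reactions are the stoichiometric CrCl2 Barbier/Nozaki–Hiyama–Kishi macrocyclisations of 2-(bromomethyl)enoate aldehydes to germacranolides and the intermolecular chromium-catalysed enantioselective 2-(alkoxycarbonyl)allylation of aldehydes.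

Step 15
Reactants: 23 (3aS,4S,6Z,10Z,11aR)-10-{[(tert-butyldiphenylsilyl)oxy]methyl}-6-methyl-3-methylidene-4-[(triethylsilyl)oxy]-3a,4,5,8,9,11a-hexahydrocyclodeca[b]furan-2(3H)-one
Product: 24 (3aR,4S,6Z,10Z,11aR)-10-{[(tert-butyldiphenylsilyl)oxy]methyl}-4-hydroxy-6-methyl-3-methylidene-3a,4,5,8,9,11a-hexahydrocyclodeca[b]furan-2(3H)-one
Conditions: PPTS (0.2 equiv), MeOH/CH2Cl2 (1:2), 0 °C
Reagents that add atoms: none
Why: Mild acid methanolysis removes the secondary triethylsilyl ether; the tert-butyldiphenylsilyl ether and the lactone are stable, and non-basic conditions avoid translactonisation to O8.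

**Side chain and completion**

Step 16
Reactants: 25 methyl (2S)-3-hydroxy-2-methylpropanoate
Product: 26 methyl (2S)-3-[(tert-butyldimethylsilyl)oxy]-2-methylpropanoate
Conditions: TBSCl, imidazole, CH2Cl2, 0 °C to rt
Reagents that add atoms: tert-butyl(chloro)dimethylsilane, CC(C)(C)[Si](C)(C)Cl
Why: Routine silylation of the primary alcohol; the α-stereocentre is not involved.

Step 17
Reactants: 26 methyl (2S)-3-[(tert-butyldimethylsilyl)oxy]-2-methylpropanoate
Product: 27 (2S)-3-[(tert-butyldimethylsilyl)oxy]-2-methylpropanoic acid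
Conditions: LiOH·H2O, THF/MeOH/H2O, 0 °C; cold 0.5 M HCl to pH 4
Reagents that add atoms: lithium hydroxide monohydrate, [Li+].[OH-].O
Why: Saponification at 0 °C is a standard way to free this acid without eroding the α-stereocentre.

Step 18
Reactants: 27 (2S)-3-[(tert-butyldimethylsilyl)oxy]-2-methylpropanoic acid; 24 (3aR,4S,6Z,10Z,11aR)-10-{[(tert-butyldiphenylsilyl)oxy]methyl}-4-hydroxy-6-methyl-3-methylidene-3a,4,5,8,9,11a-hexahydrocyclodeca[b]furan-2(3H)-one
Product: 29 (3aR,4S,6Z,10Z,11aR)-10-{[(tert-butyldiphenylsilyl)oxy]methyl}-6-methyl-3-methylidene-2-oxo-2,3,3a,4,5,8,9,11a-octahydrocyclodeca[b]furan-4-yl (2S)-3-[(tert-butyldimethylsilyl)oxy]-2-methylpropanoate, via mixed anhydride 28 (not isolated)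
Conditions: 2,4,6-trichlorobenzoyl chloride, Et3N, THF, rt; then 24, DMAP, toluene, rt
Reagents that add atoms: none
Why: Yamaguchi esterification acylates the hindered secondary C8 alcohol with retention at C8 and without epimerising the acid.

Step 19
Reactants: 29 (3aR,4S,6Z,10Z,11aR)-10-{[(tert-butyldiphenylsilyl)oxy]methyl}-6-methyl-3-methylidene-2-oxo-2,3,3a,4,5,8,9,11a-octahydrocyclodeca[b]furan-4-yl (2S)-3-[(tert-butyldimethylsilyl)oxy]-2-methylpropanoate
Product: 30 (3aR,4S,6Z,10Z,11aR)-10-(hydroxymethyl)-6-methyl-3-methylidene-2-oxo-2,3,3a,4,5,8,9,11a-octahydrocyclodeca[b]furan-4-yl (2S)-3-hydroxy-2-methylpropanoate (target)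
Conditions: HF·pyridine, pyridine, THF, 0 °C to rt
Reagents that add atoms: none
Why: Buffered fluoride desilylation removes both primary silyl ethers without touching the α-methylene lactone, the ester or any stereocentre.

**Compound list**
1 | 2,3-dihydrofuran | C1=COCC1 | starting material
2 | 5-lithio-2,3-dihydrofuran | [Li]C1=CCCO1 | intermediate
3 | lithium methyl[(2Z)-5-(lithiooxy)pent-2-en-2-yl]cuprate (copper cis to the oxyethyl chain) | [Li+].C[Cu-]/C(C)=C\CCO[Li] | intermediate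
4 | (3Z)-4-iodopent-3-en-1-ol | OCC/C=C(/C)I | intermediate
5 | (R)-glycidol, (2R)-oxiran-2-ylmethanol | OC[C@@H]1CO1 | starting material
6 | (2S)-triethyl(oxiran-2-ylmethoxy)silane | CC[Si](CC)(CC)OC[C@@H]1CO1 | intermediate
7 | lithium (3E)-4-lithiopent-3-en-1-olate (lithium cis to the oxyethyl chain) | [Li]OCC/C=C(/C)[Li] | intermediate
8 | (2S,4Z)-4-methyl-1-[(triethylsilyl)oxy]hept-4-ene-2,7-diol | OCC/C=C(/C)C[C@H](O)CO[Si](CC)(CC)CC | intermediate
9 | (2S,4Z)-7-iodo-4-methyl-1-[(triethylsilyl)oxy]hept-4-en-2-ol | ICC/C=C(/C)C[C@H](O)CO[Si](CC)(CC)CC | intermediate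
10 | (2S,4Z)-7-iodo-4-methyl-1,2-bis[(triethylsilyl)oxy]hept-4-ene | ICC/C=C(/C)C[C@H](O[Si](CC)(CC)CC)CO[Si](CC)(CC)CC | intermediate
11 | but-2-yne-1,4-diol | OCC#CCO | starting material
12 | (2E)-2-(tributylstannyl)but-2-ene-1,4-diol | OC/C=C(/[Sn](CCCC)(CCCC)CCCC)CO | intermediate
13 | (2E)-2-(tributylstannyl)-4-[(triethylsilyl)oxy]but-2-en-1-ol | CC[Si](CC)(CC)OC/C=C(/[Sn](CCCC)(CCCC)CCCC)CO | intermediate
14 | (2E)-1-[(tert-butyldiphenylsilyl)oxy]-2-(tributylstannyl)-4-[(triethylsilyl)oxy]but-2-ene | CC[Si](CC)(CC)OC/C=C(/[Sn](CCCC)(CCCC)CCCC)CO[Si](c1ccccc1)(c1ccccc1)C(C)(C)C | intermediate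
15 | (2E)-1-[(tert-butyldiphenylsilyl)oxy]-2-iodo-4-[(triethylsilyl)oxy]but-2-ene | CC[Si](CC)(CC)OC/C=C(/I)CO[Si](c1ccccc1)(c1ccccc1)C(C)(C)C | intermediate
16 | [(3Z,6S)-4-methyl-6,7-bis(triethylsilyloxy)hept-3-en-1-yl]zinc iodide | I[Zn]CC/C=C(/C)C[C@H](O[Si](CC)(CC)CC)CO[Si](CC)(CC)CC | intermediate
17 | (2Z,6Z,9S)-3-{[(tert-butyldiphenylsilyl)oxy]methyl}-7-methyl-1,9,10-tris[(triethylsilyl)oxy]deca-2,6-diene | CC[Si](CC)(CC)OC/C=C(\CO[Si](c1ccccc1)(c1ccccc1)C(C)(C)C)CC/C=C(/C)C[C@H](O[Si](CC)(CC)CC)CO[Si](CC)(CC)CC | intermediate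
18 | (2Z,6Z,9S)-3-{[(tert-butyldiphenylsilyl)oxy]methyl}-7-methyl-9-[(triethylsilyl)oxy]deca-2,6-dienedial | O=C/C=C(\CO[Si](c1ccccc1)(c1ccccc1)C(C)(C)C)CC/C=C(/C)C[C@H](O[Si](CC)(CC)CC)C=O | intermediate
19 | methyl acrylate | C=CC(=O)OC | starting material
20 | methyl (4S,6Z,10Z)-10-{[(tert-butyldiphenylsilyl)oxy]methyl}-3-hydroxy-6-methyl-2-methylidene-12-oxo-4-[(triethylsilyl)oxy]dodeca-6,10-dienoate (C3 epimer mixture) | O=C/C=C(\CO[Si](c1ccccc1)(c1ccccc1)C(C)(C)C)CC/C=C(/C)C[C@H](O[Si](CC)(CC)CC)C(O)C(=C)C(=O)OC | intermediate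
21 | methyl (2Z,4S,6Z,10Z)-2-(bromomethyl)-10-{[(tert-butyldiphenylsilyl)oxy]methyl}-6-methyl-12-oxo-4-[(triethylsilyl)oxy]dodeca-2,6,10-trienoate | O=C/C=C(\CO[Si](c1ccccc1)(c1ccccc1)C(C)(C)C)CC/C=C(/C)C[C@H](O[Si](CC)(CC)CC)/C=C(\CBr)C(=O)OC | intermediate
22 | methyl 2-[(1S,2R,3Z,7Z,10S)-4-{[(tert-butyldiphenylsilyl)oxy]methyl}-2-hydroxy-8-methyl-10-[(triethylsilyl)oxy]cyclodeca-3,7-dien-1-yl]prop-2-enoate | C=C(C(=O)OC)[C@H]1[C@H](O)/C=C(\CO[Si](c2ccccc2)(c2ccccc2)C(C)(C)C)CC/C=C(/C)C[C@@H]1O[Si](CC)(CC)CC | intermediate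
23 | (3aS,4S,6Z,10Z,11aR)-10-{[(tert-butyldiphenylsilyl)oxy]methyl}-6-methyl-3-methylidene-4-[(triethylsilyl)oxy]-3a,4,5,8,9,11a-hexahydrocyclodeca[b]furan-2(3H)-one | C=C1C(=O)O[C@@H]2/C=C(\CO[Si](c3ccccc3)(c3ccccc3)C(C)(C)C)CC/C=C(/C)C[C@H](O[Si](CC)(CC)CC)[C@@H]12 | intermediate
24 | (3aR,4S,6Z,10Z,11aR)-10-{[(tert-butyldiphenylsilyl)oxy]methyl}-4-hydroxy-6-methyl-3-methylidene-3a,4,5,8,9,11a-hexahydrocyclodeca[b]furan-2(3H)-one | C=C1C(=O)O[C@@H]2/C=C(\CO[Si](c3ccccc3)(c3ccccc3)C(C)(C)C)CC/C=C(/C)C[C@H](O)[C@@H]12 | intermediate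
25 | methyl (2S)-3-hydroxy-2-methylpropanoate | COC(=O)[C@@H](C)CO | starting material
26 | methyl (2S)-3-[(tert-butyldimethylsilyl)oxy]-2-methylpropanoate | COC(=O)[C@@H](C)CO[Si](C)(C)C(C)(C)C | intermediate
27 | (2S)-3-[(tert-butyldimethylsilyl)oxy]-2-methylpropanoic acid | OC(=O)[C@@H](C)CO[Si](C)(C)C(C)(C)C | intermediate
28 | (2S)-3-[(tert-butyldimethylsilyl)oxy]-2-methylpropanoic 2,4,6-trichlorobenzoic anhydride | O=C(OC(=O)c1c(Cl)cc(Cl)cc1Cl)[C@@H](C)CO[Si](C)(C)C(C)(C)C | intermediate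
29 | (3aR,4S,6Z,10Z,11aR)-10-{[(tert-butyldiphenylsilyl)oxy]methyl}-6-methyl-3-methylidene-2-oxo-2,3,3a,4,5,8,9,11a-octahydrocyclodeca[b]furan-4-yl (2S)-3-[(tert-butyldimethylsilyl)oxy]-2-methylpropanoate | C=C1C(=O)O[C@@H]2/C=C(\CO[Si](c3ccccc3)(c3ccccc3)C(C)(C)C)CC/C=C(/C)C[C@H](OC(=O)[C@@H](C)CO[Si](C)(C)C(C)(C)C)[C@@H]12 | intermediate
30 | (3aR,4S,6Z,10Z,11aR)-10-(hydroxymethyl)-6-methyl-3-methylidene-2-oxo-2,3,3a,4,5,8,9,11a-octahydrocyclodeca[b]furan-4-yl (2S)-3-hydroxy-2-methylpropanoate | C=C1C(=O)O[C@@H]2/C=C(\CO)CC/C=C(/C)C[C@H](OC(=O)[C@@H](C)CO)[C@@H]12 | target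

**Step count**
Total: 19 steps. Longest linear sequence: 12 steps (1, 3, 4, 5, 10, 11, 12, 13, 14, 15, 18, 19; the path through steps 6–9 is equally long).

**Steps most likely to fail, with fallbacks**

Step 14, the new ring closure, is the most uncertain. Catalyst turnover at high dilution, uncatalysed background reduction of the bromide by Mn, and mismatching between ligand and the C8 centre could each erode yield or diastereoselectivity. The fallback uses known chemistry and drops catalyst control. It sets out from 21: stoichiometric CrCl2 (4 equiv) in THF/DMF at 2 mM, the established substrate-controlled Barbier-type closure for 1(10)-Z germacranolides, gives 22 and from it 23 directly. Material that closes with the wrong C6 configuration appears as the C6-epimeric hydroxy ester F1, which lactonises to the cis-fused lactone F2. Saponification of F2 (LiOH, THF/H2O, 0 °C, neutralised to pH 6 and used at once) gives the hydroxy acid F3. Mitsunobu lactonisation of F3 (PPh3, DIAD, toluene, 0 °C) inverts C6 and comes back to the route at 23.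

Step 12 is the second risk. The Baylis–Hillman reaction is slow, DABCO may epimerise the α-silyloxy aldehyde at C8, and selectivity over the C6 enal is assumed, not proven. The fallback sets out from 18 and replaces amine catalysis by vinylalumination. Methyl propiolate is hydroaluminated with i-Bu2AlH and N-methylmorpholine N-oxide in THF at 0 °C to methyl 2-(diisobutylalumanyl)prop-2-enoate F4. This reagent adds at −78 to −20 °C, under non-basic conditions, to the more electrophilic C7 aldehyde and comes back to the route at 20.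

Step 3 is the third risk. The alkenyllithium carries a free lithium alkoxide, which can sequester BF3 or lower the yield of the epoxide opening. The fallback sets out from 4 and uses a protecting-group relay. NaH and 4-methoxybenzyl chloride give 1-({[(3Z)-4-iodopent-3-en-1-yl]oxy}methyl)-4-methoxybenzene F5. t-BuLi converts it into the alkenyllithium F6, which opens 6 with BF3·OEt2 to the secondary alcohol F7. TESCl/imidazole gives the bis(triethylsilyl) ether F8, DDQ in CH2Cl2/pH 7 buffer frees the primary alcohol F9, and I2/PPh3/imidazole comes back to the route at 10.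

**Further compounds**
F1 | step 14 | methyl 2-[(1S,2S,3Z,7Z,10S)-4-{[(tert-butyldiphenylsilyl)oxy]methyl}-2-hydroxy-8-methyl-10-[(triethylsilyl)oxy]cyclodeca-3,7-dien-1-yl]prop-2-enoate | C=C(C(=O)OC)[C@H]1[C@@H](O)/C=C(\CO[Si](c2ccccc2)(c2ccccc2)C(C)(C)C)CC/C=C(/C)C[C@@H]1O[Si](CC)(CC)CC
F2 | step 14 | (3aS,4S,6Z,10Z,11aS)-10-{[(tert-butyldiphenylsilyl)oxy]methyl}-6-methyl-3-methylidene-4-[(triethylsilyl)oxy]-3a,4,5,8,9,11a-hexahydrocyclodeca[b]furan-2(3H)-one | C=C1C(=O)O[C@H]2/C=C(\CO[Si](c3ccccc3)(c3ccccc3)C(C)(C)C)CC/C=C(/C)C[C@H](O[Si](CC)(CC)CC)[C@@H]12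
F3 | step 14 | 2-[(1S,2S,3Z,7Z,10S)-4-{[(tert-butyldiphenylsilyl)oxy]methyl}-2-hydroxy-8-methyl-10-[(triethylsilyl)oxy]cyclodeca-3,7-dien-1-yl]prop-2-enoic acid | C=C(C(=O)O)[C@H]1[C@@H](O)/C=C(\CO[Si](c2ccccc2)(c2ccccc2)C(C)(C)C)CC/C=C(/C)C[C@@H]1O[Si](CC)(CC)CC
F4 | step 12 | methyl 2-(diisobutylalumanyl)prop-2-enoate | C=C(C(=O)OC)[Al](CC(C)C)CC(C)C
F5 | step 3 | 1-({[(3Z)-4-iodopent-3-en-1-yl]oxy}methyl)-4-methoxybenzene | COc1ccc(COCC/C=C(/C)I)cc1
F6 | step 3 | {(2E)-5-[(4-methoxybenzyl)oxy]pent-2-en-2-yl}lithium (lithium cis to the chain) | COc1ccc(COCC/C=C(/C)[Li])cc1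
F7 | step 3 | (2S,4Z)-7-[(4-methoxybenzyl)oxy]-4-methyl-1-[(triethylsilyl)oxy]hept-4-en-2-ol | COc1ccc(COCC/C=C(/C)C[C@H](O)CO[Si](CC)(CC)CC)cc1
F8 | step 3 | (2S,4Z)-7-[(4-methoxybenzyl)oxy]-4-methyl-1,2-bis[(triethylsilyl)oxy]hept-4-ene | COc1ccc(COCC/C=C(/C)C[C@H](O[Si](CC)(CC)CC)CO[Si](CC)(CC)CC)cc1
F9 | step 3 | (3Z,6S)-4-methyl-6,7-bis[(triethylsilyl)oxy]hept-3-en-1-ol | OCC/C=C(/C)C[C@H](O[Si](CC)(CC)CC)CO[Si](CC)(CC)CC
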